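**Plan**

- Retrosynthesis: after removal of the two MOM ethers, the 7-O-silyl group and the 5-O-methyl group, ring A is cut away whole along C4a–C5, C5–C6, C7–C8 and C8–C8a. This leaves a 5-aryl-2-(diazoacetyl)-4-pyranone (ring C carrying ring B) and (triisopropylsilyloxy)ethyne.
- Enabling feature: ring A has oxygen on C5 and C7 in a meta relation, C5 sits directly on the fusion carbon C4a, and C6 and C8 carry hydrogen. That is the imprint of a ketene carbon (C5), an oxygenated alkyne (C6, C7) and a former diazo carbon (C8) annulated onto the C8a=C4a edge of an existing pyranone.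
- Further cuts: the C3–C1′ bond (Suzuki coupling of kojic acid 5-triflate with an arylboronate), the aryl C–B bond (steric C–H borylation) and the prenyl C–C bond (ortho-lithiation of catechol bis-MOM ether).
- Forward order: ring B is dressed first and joined to the kojic acid pyranone (ring C); the CH2OH arm is raised to COCHN2; ring A is closed last as a phenol; 5-O-methylation, desilylation and MOM removal finish the route.
- Stereochemistry: the target has no stereocentre and no stereogenic double bond, so only regiochemistry is controlled. The 5-OH/7-O differentiation comes from the benzannulation itself (free chelated OH against silyl ether).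

Key step: step 10

Abbreviation and numbering: Ar = 3,4-bis(methoxymethoxy)-5-(3-methylbut-2-en-1-yl)phenyl; in step 10 the pyranone atoms are called by their later chromone numbers.

Assumption: diazomethane is supplied as a dried ethereal solution and tert-butyl hydroperoxide as an anhydrous solution in decane.

**Route**

Step 1
Reactants: 1 catechol
Product: 2 1,2-bis(methoxymethoxy)benzene
Conditions: MOMCl, i-Pr2NEt, CH2Cl2, 0 °C → rt
Reagents that add atoms: chloromethyl methyl ether, COCCl
Why: O-alkylation of both phenols by the reactive α-chloro ether (Williamson-type acetal formation) gives the bis-MOM ether, which is stable to bases and organometallics and serves as the directing group for the next step.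

Step 2
Reactants: 2 1,2-bis(methoxymethoxy)benzene; 3 prenyl bromide (1-bromo-3-methylbut-2-ene)
Product: 5 1,2-bis(methoxymethoxy)-3-(3-methylbut-2-en-1-yl)benzene, via aryllithium 4 (not isolated)
Conditions: n-BuLi, THF, 0 °C → rt; CuBr·SMe2 (10 mol %), 3, −78 °C → rt
Reagents that add atoms: none
Why: The MOM ethers direct lithiation to the ortho position C3 (directed ortho-metalation), and copper-catalysed allylic substitution of prenyl bromide by the aryllithium should take place at the primary carbon to give the linear prenyl arene.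

Step 3
Reactants: 5 1,2-bis(methoxymethoxy)-3-(3-methylbut-2-en-1-yl)benzene
Product: 6 2-Ar-4,4,5,5-tetramethyl-1,3,2-dioxaborolane
Conditions: [Ir(OMe)(cod)]2 (1.5 mol %), 4,4′-di-tert-butyl-2,2′-bipyridine (3 mol %), B2pin2 (1.0 equiv), THF, 60 °C
Reagents that add atoms: bis(pinacolato)diboron, CC1(C)OB(OC1(C)C)B1OC(C)(C)C(C)(C)O1
Why: Iridium-catalysed aromatic C–H borylation is governed by sterics, so boron should enter at C5, the only ring C–H flanked by two hydrogens (para to the inner MOM ether, meta to prenyl), while the hindered trisubstituted olefin is expected to stay untouched.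

Step 4
Reactants: 7 kojic acid
Product: 8 6-(hydroxymethyl)-4-oxo-4H-pyran-3-yl trifluoromethanesulfonate
Conditions: PhNTf2, Et3N, DMF, 0 °C → rt
Reagents that add atoms: N-phenylbis(trifluoromethanesulfonimide), O=S(=O)(N(c1ccccc1)S(=O)(=O)C(F)(F)F)C(F)(F)F
Why: Only the acidic enolic 5-OH is ionised by Et3N, and PhNTf2 sulfonylates oxyanions but not neutral primary alcohols, so chemoselective O-triflation of the phenol-like position is expected.

Step 5
Reactants: 8 6-(hydroxymethyl)-4-oxo-4H-pyran-3-yl trifluoromethanesulfonate; 6 2-Ar-4,4,5,5-tetramethyl-1,3,2-dioxaborolane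
Product: 9 5-Ar-2-(hydroxymethyl)-4H-pyran-4-one
Conditions: Pd(PPh3)4 (5 mol %), K3PO4, 1,4-dioxane/H2O, 80 °C
Reagents that add atoms: none
Why: Suzuki–Miyaura coupling, in which the electron-poor pyranonyl triflate adds readily to zerovalent palladium and the phosphate-activated boronate delivers the aryl group, while the free primary alcohol, the MOM ethers and the prenyl olefin are spectators.

Step 6
Reactants: 9 5-Ar-2-(hydroxymethyl)-4H-pyran-4-one
Product: 11 5-Ar-4-oxo-4H-pyran-2-carboxylic acid, via aldehyde 10 (not isolated)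
Conditions: TEMPO (20 mol %), PhI(OAc)2 (2.2 equiv), MeCN/H2O, rt
Reagents that add atoms: water, O
Why: Oxoammonium-mediated oxidation (TEMPO/PhI(OAc)2) takes the allylic-type primary alcohol to the electron-poor aldehyde, whose hydrate is oxidised on to the acid under nearly neutral conditions that spare the MOM ethers, the electron-rich arene and the prenyl group.

Step 7
Reactants: 11 5-Ar-4-oxo-4H-pyran-2-carboxylic acid
Product: 13 5-Ar-2-(diazoacetyl)-4H-pyran-4-one, via mixed anhydride 12 (not isolated)
Conditions: i-BuOCOCl, N-methylmorpholine, THF, −15 °C; CH2N2, Et2O, 0 °C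
Reagents that add atoms: diazomethane, C=[N+]=[N-]
Why: Acylation of diazomethane by a mixed carbonic anhydride (the diazoketone stage of an Arndt–Eistert sequence) proceeds without free HCl, so the MOM ethers survive, and the departing isobutyl carbonate deprotonates the acyl diazonium intermediate.

Step 8
Reactants: 14 ethynyltrimethylsilane
Product: 17 triisopropyl{[(trimethylsilyl)ethynyl]oxy}silane, via lithium acetylide 15 (not isolated), via lithium ynolate 16 (not isolated)
Conditions: n-BuLi, THF, −78 °C; t-BuOOLi (from t-BuOOH and LiN(SiMe3)2, THF, −78 °C), −78 → 0 °C; i-Pr3SiOTf, −78 °C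
Reagents that add atoms: tert-butyl hydroperoxide, CC(C)(C)OO; triisopropylsilyl trifluoromethanesulfonate, CC(C)[Si](OS(=O)(=O)C(F)(F)F)(C(C)C)C(C)C
Why: Oxidation of the lithium acetylide by lithium tert-butyl peroxide (nucleophilic displacement at the peroxide oxygen) gives the ynolate, and the bulky silyl triflate should react at oxygen and not at the silyl-shielded carbon, the established way to triisopropylsilyl ynol ethers.

Step 9
Reactants: 17 triisopropyl{[(trimethylsilyl)ethynyl]oxy}silane
Product: 18 (triisopropylsilyloxy)ethyne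
Conditions: K2CO3 (cat.), MeOH, 0 °C, short contact time; pentane extraction
Reagents that add atoms: none
Why: Methoxide-catalysed protodesilylation cleaves the C(sp)–SiMe3 bond quickly, whereas the hindered O–Si(i-Pr)3 bond is attacked only slowly, as in the selective unmasking of trimethylsilyl alkynes beside triisopropylsilyl groups.

Step 10
Reactants: 13 5-Ar-2-(diazoacetyl)-4H-pyran-4-one; 18 (triisopropylsilyloxy)ethyne
Product: 23 5-hydroxy-7-(triisopropylsilyloxy)-3-Ar-4H-chromen-4-one, via pyranonylketene 19 (not isolated), via siloxycyclobutenone 20 (not isolated), via dienylketene 21 (not isolated), via cyclohexadienone 22 (not isolated)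
Conditions: 18 (2.5 equiv), ClCH2CH2Cl (degassed), hν 365 nm, rt; then 80 °C in the dark
Reagents that add atoms: none
Why: Long-wavelength excitation of the diazoketone expels N2 and the pyranon-2-yl group shifts to the carbene carbon (Wolff rearrangement, forming C8–C8a) to give ketene 19, which is intercepted by the electron-rich alkyne 18 in a [2+2] cycloaddition (C5–C6 and C7–C8) to give 20. On warming, 20 opens by a reversible four-electron electrocyclic reaction to dienylketene 21, whose ketene carbon closes onto pyranone C3 in a thermal disrotatory six-electron electrocyclization (C4a–C5, the single ring closure, forming the six-membered carbocycle ring A), and keto tautomer 22 aromatises to the phenol by a proton shift. The closest known reaction is the Danheiser benzannulation of aryl, hetaryl and alkenyl diazomethyl ketones with silyloxyalkynes, which gives resorcinol monosilyl ethers with the free OH next to the ring fusion, as needed here. No stereocentre survives, since the sp3 centres of 20 and 22 are transient and racemic and 23 is planar. Two regiochemical demands are met by the substrates themselves, because the polarised alkyne bonds through its nucleophilic CH terminus to the electrophilic ketene carbon (silyloxy therefore ends on C7) and because pyranone C3 is the only carbon within reach of the ketene terminus, the other neighbour of C2 being the ring oxygen. Chemoselectivity towards the photolabile 4-pyranone is sought by irradiating at 365 nm, where the diazoketone n–π* band absorbs and the pyranone and the silyloxyalkyne hardly do, and the excess of 18 keeps ketene dimerisation down.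

Step 11
Reactants: 23 5-hydroxy-7-(triisopropylsilyloxy)-3-Ar-4H-chromen-4-one
Product: 24 5-methoxy-7-(triisopropylsilyloxy)-3-Ar-4H-chromen-4-one
Conditions: MeI (excess), Ag2O, MeCN, 40 °C, dark
Reagents that add atoms: iodomethane, CI
Why: Purdie methylation, in which Ag2O activates MeI and takes up the acid under essentially neutral conditions, should methylate the hydrogen-bonded 5-OH without loosening the aryl silyl ether that masks the more reactive 7-oxygen.

Step 12
Reactants: 24 5-methoxy-7-(triisopropylsilyloxy)-3-Ar-4H-chromen-4-one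
Product: 25 7-hydroxy-5-methoxy-3-Ar-4H-chromen-4-one
Conditions: n-Bu4NF, AcOH, THF, 0 °C
Reagents that add atoms: none
Why: Fluoride-induced cleavage of the aryl silyl ether is driven by the strong Si–F bond, and the acetic acid buffer protonates the liberated 7-phenoxide so that the base-sensitive chromone is not exposed to naked fluoride.

Step 13
Reactants: 25 7-hydroxy-5-methoxy-3-Ar-4H-chromen-4-one
Product: 26 glisoflavone, 3-[3,4-dihydroxy-5-(3-methylbut-2-en-1-yl)phenyl]-7-hydroxy-5-methoxy-4H-chromen-4-one
Conditions: HCl (3 M aq.), MeOH, 45 °C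
Reagents that add atoms: none
Why: Acid-catalysed acetal exchange with methanol removes both MOM groups as dimethoxymethane, and dilute acid at moderate temperature is chosen so that the ortho-prenyl phenol does not cyclise to a chroman.

**Compound list**

1 | catechol | Oc1ccccc1O | starting material
2 | 1,2-bis(methoxymethoxy)benzene | COCOc1ccccc1OCOC | intermediate
3 | prenyl bromide (1-bromo-3-methylbut-2-ene) | CC(C)=CCBr | starting material
4 | [2,3-bis(methoxymethoxy)phenyl]lithium | [Li]c1cccc(OCOC)c1OCOC | intermediate (not isolated)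
5 | 1,2-bis(methoxymethoxy)-3-(3-methylbut-2-en-1-yl)benzene | COCOc1cccc(CC=C(C)C)c1OCOC | intermediate
6 | 2-[3,4-bis(methoxymethoxy)-5-(3-methylbut-2-en-1-yl)phenyl]-4,4,5,5-tetramethyl-1,3,2-dioxaborolane | COCOc1cc(B2OC(C)(C)C(C)(C)O2)cc(CC=C(C)C)c1OCOC | intermediate
7 | kojic acid (5-hydroxy-2-(hydroxymethyl)-4H-pyran-4-one) | OCc1cc(=O)c(O)co1 | starting material
8 | 6-(hydroxymethyl)-4-oxo-4H-pyran-3-yl trifluoromethanesulfonate | OCc1cc(=O)c(OS(=O)(=O)C(F)(F)F)co1 | intermediate
9 | 5-[3,4-bis(methoxymethoxy)-5-(3-methylbut-2-en-1-yl)phenyl]-2-(hydroxymethyl)-4H-pyran-4-one | OCc1cc(=O)c(-c2cc(OCOC)c(OCOC)c(CC=C(C)C)c2)co1 | intermediate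
10 | 5-[3,4-bis(methoxymethoxy)-5-(3-methylbut-2-en-1-yl)phenyl]-4-oxo-4H-pyran-2-carbaldehyde | O=Cc1cc(=O)c(-c2cc(OCOC)c(OCOC)c(CC=C(C)C)c2)co1 | intermediate (not isolated)
11 | 5-[3,4-bis(methoxymethoxy)-5-(3-methylbut-2-en-1-yl)phenyl]-4-oxo-4H-pyran-2-carboxylic acid | OC(=O)c1cc(=O)c(-c2cc(OCOC)c(OCOC)c(CC=C(C)C)c2)co1 | intermediate
12 | mixed anhydride of 11 with isobutyl hydrogen carbonate | CC(C)COC(=O)OC(=O)c1cc(=O)c(-c2cc(OCOC)c(OCOC)c(CC=C(C)C)c2)co1 | intermediate (not isolated)
13 | 5-[3,4-bis(methoxymethoxy)-5-(3-methylbut-2-en-1-yl)phenyl]-2-(diazoacetyl)-4H-pyran-4-one | [N-]=[N+]=CC(=O)c1cc(=O)c(-c2cc(OCOC)c(OCOC)c(CC=C(C)C)c2)co1 | intermediate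
14 | ethynyltrimethylsilane | C#C[Si](C)(C)C | starting material
15 | lithium (trimethylsilyl)acetylide | [Li]C#C[Si](C)(C)C | intermediate (not isolated)
16 | lithium 2-(trimethylsilyl)ethynolate | [Li]OC#C[Si](C)(C)C | intermediate (not isolated)
17 | triisopropyl{[(trimethylsilyl)ethynyl]oxy}silane | C[Si](C)(C)C#CO[Si](C(C)C)(C(C)C)C(C)C | intermediate
18 | (triisopropylsilyloxy)ethyne | C#CO[Si](C(C)C)(C(C)C)C(C)C | intermediate
19 | 5-Ar-2-(2-oxoethenyl)-4H-pyran-4-one (pyranonylketene) | O=C=Cc1cc(=O)c(-c2cc(OCOC)c(OCOC)c(CC=C(C)C)c2)co1 | intermediate (not isolated)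
20 | 4-(5-Ar-4-oxo-4H-pyran-2-yl)-3-(triisopropylsilyloxy)cyclobut-2-en-1-one (racemic) | O=C1C=C(O[Si](C(C)C)(C(C)C)C(C)C)C1c1cc(=O)c(-c2cc(OCOC)c(OCOC)c(CC=C(C)C)c2)co1 | intermediate (not isolated)
21 | 5-Ar-2-[4-oxo-2-(triisopropylsilyloxy)buta-1,3-dien-1-yl]-4H-pyran-4-one, ketenyl carbon cis to the pyranonyl group across the central C=C | O=C=C/C(O[Si](C(C)C)(C(C)C)C(C)C)=C\c1cc(=O)c(-c2cc(OCOC)c(OCOC)c(CC=C(C)C)c2)co1 | intermediate (not isolated)
22 | 3-Ar-7-(triisopropylsilyloxy)-4aH-chromene-4,5-dione (keto tautomer of 23, racemic) | O=C1C=C(O[Si](C(C)C)(C(C)C)C(C)C)C=C2OC=C(-c3cc(OCOC)c(OCOC)c(CC=C(C)C)c3)C(=O)C12 | intermediate (not isolated)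
23 | 5-hydroxy-7-(triisopropylsilyloxy)-3-[3,4-bis(methoxymethoxy)-5-(3-methylbut-2-en-1-yl)phenyl]-4H-chromen-4-one | Oc1cc(O[Si](C(C)C)(C(C)C)C(C)C)cc2occ(-c3cc(OCOC)c(OCOC)c(CC=C(C)C)c3)c(=O)c12 | intermediate
24 | 5-methoxy-7-(triisopropylsilyloxy)-3-[3,4-bis(methoxymethoxy)-5-(3-methylbut-2-en-1-yl)phenyl]-4H-chromen-4-one | COc1cc(O[Si](C(C)C)(C(C)C)C(C)C)cc2occ(-c3cc(OCOC)c(OCOC)c(CC=C(C)C)c3)c(=O)c12 | intermediate
25 | 7-hydroxy-5-methoxy-3-[3,4-bis(methoxymethoxy)-5-(3-methylbut-2-en-1-yl)phenyl]-4H-chromen-4-one | COc1cc(O)cc2occ(-c3cc(OCOC)c(OCOC)c(CC=C(C)C)c3)c(=O)c12 | intermediate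
26 | glisoflavone | COc1cc(O)cc2occ(-c3cc(O)c(O)c(CC=C(C)C)c3)c(=O)c12 | target

**Step count**

Total: 13 steps. Longest linear sequence: 10 steps (steps 1, 2, 3, 5, 6, 7, 10, 11, 12, 13, from catechol).

**Steps most likely to fail**

Step 10. The pyranone chromophore or the chromone product may absorb competitively and photoisomerise, the ketene may dimerise before the alkyne traps it, or the cyclobutenone may not open and close cleanly. The fallback sets out from 13, makes the same ketene without light, and returns at 23. Silver-catalysed Wolff rearrangement of 13 in the dark (PhCO2Ag, Et3N, THF/H2O, rt, the Arndt–Eistert homologation) should give (5-Ar-4-oxo-4H-pyran-2-yl)acetic acid F1. Treatment with 1-chloro-N,N,2-trimethylprop-1-en-1-amine in CH2Cl2 should convert it without free HCl into (5-Ar-4-oxo-4H-pyran-2-yl)acetyl chloride F2. Slow addition of Et3N to F2 and excess 18 in toluene should generate ketene 19 by dehydrochlorination, and 19 then follows the same thermal course through 20, 21 and 22 at 80 °C to give 23.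

Step 7. Diazomethane may add as a dipole across the doubly activated C2=C3 bond of the acylpyranone, or attack the carbonate carbonyl of 12, in place of clean C-acylation. The fallback sets out from 11, builds the carbon skeleton first and introduces the diazo group last by detrifluoroacetylative diazo transfer, and returns at 13. Thioesterification (EtSH, EDC, DMAP, CH2Cl2) should give S-ethyl 5-Ar-4-oxo-4H-pyran-2-carbothioate F3. Fukuyama coupling with MeZnI and PdCl2(PPh3)2 in toluene should give 2-acetyl-5-Ar-4H-pyran-4-one F4, the organozinc leaving the pyranone alone. Enolisation with LiN(SiMe3)2 and trapping with CF3CO2CH2CF3 at −78 °C should give 4,4,4-trifluoro-1-(5-Ar-4-oxo-4H-pyran-2-yl)butane-1,3-dione F5. Diazo transfer with MsN3, Et3N and water in MeCN, with loss of the trifluoroacetyl group, should then give 13.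

Step 3. The iridium boryl species or the pinacolborane formed may hydroborate the prenyl olefin or borylate its vinylic or allylic C–H bonds, which would erode the arene borylation. The fallback sets out from 2, borylates before any olefin is present, brings in the prenyl group last by cross-coupling, and returns at 6. Lithiation of 2 as in step 2 (via 4) and quenching with BrCCl2CCl2Br should give 1-bromo-2,3-bis(methoxymethoxy)benzene F6. The same iridium-catalysed borylation should give 2-[3-bromo-4,5-bis(methoxymethoxy)phenyl]-4,4,5,5-tetramethyl-1,3,2-dioxaborolane F7. Base-free, linear-selective Negishi coupling of F7 with prenylzinc bromide F8 (from 3, zinc dust and LiCl in THF) under Pd(OAc)2/CPhos catalysis should give 6, the pinacol boronate being inert in the absence of base.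

**Further compounds**

F1 | step 10 | {5-[3,4-bis(methoxymethoxy)-5-(3-methylbut-2-en-1-yl)phenyl]-4-oxo-4H-pyran-2-yl}acetic acid | OC(=O)Cc1cc(=O)c(-c2cc(OCOC)c(OCOC)c(CC=C(C)C)c2)co1
F2 | step 10 | {5-[3,4-bis(methoxymethoxy)-5-(3-methylbut-2-en-1-yl)phenyl]-4-oxo-4H-pyran-2-yl}acetyl chloride | ClC(=O)Cc1cc(=O)c(-c2cc(OCOC)c(OCOC)c(CC=C(C)C)c2)co1
F3 | step 7 | S-ethyl 5-[3,4-bis(methoxymethoxy)-5-(3-methylbut-2-en-1-yl)phenyl]-4-oxo-4H-pyran-2-carbothioate | CCSC(=O)c1cc(=O)c(-c2cc(OCOC)c(OCOC)c(CC=C(C)C)c2)co1
F4 | step 7 | 2-acetyl-5-[3,4-bis(methoxymethoxy)-5-(3-methylbut-2-en-1-yl)phenyl]-4H-pyran-4-one | CC(=O)c1cc(=O)c(-c2cc(OCOC)c(OCOC)c(CC=C(C)C)c2)co1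
F5 | step 7 | 4,4,4-trifluoro-1-{5-[3,4-bis(methoxymethoxy)-5-(3-methylbut-2-en-1-yl)phenyl]-4-oxo-4H-pyran-2-yl}butane-1,3-dione | O=C(CC(=O)C(F)(F)F)c1cc(=O)c(-c2cc(OCOC)c(OCOC)c(CC=C(C)C)c2)co1
F6 | step 3 | 1-bromo-2,3-bis(methoxymethoxy)benzene | COCOc1cccc(Br)c1OCOC
F7 | step 3 | 2-[3-bromo-4,5-bis(methoxymethoxy)phenyl]-4,4,5,5-tetramethyl-1,3,2-dioxaborolane | COCOc1cc(B2OC(C)(C)C(C)(C)O2)cc(Br)c1OCOC
F8 | step 3 | prenylzinc bromide | CC(C)=CC[Zn]Br
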